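The route rests on cutting the C2–C3 bond of the tetrahydrofuran. In the open-chain form, the future C2 is the CH2 of a 4-alkoxy-3-methoxybenzyl group on O1; flanked by that oxygen and an electron-rich arene, its hydrogens are the most hydridic ones lying 1,5 to C3. A dirhodium carbene raised at C3 from an α-diazo ester inserts there, closing ring O1–C2–C3–C4–C5 and setting C2 and C3 at once, opposite the cis C4-methyl/C5-aryl pair. The precursor is the α-diazo methyl ester of a syn-crotylation-derived dibenzylic ether that already carries both threo side chains, built from lactate, as silyl ethers.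

Key step: step 16

Remark on the chemistry (assumption): the ring is numbered O1, C2 (the former benzylic CH2 of the ether), C3, C4, C5, and the target is read from its SMILES as (2S,3R,4R,5S) with two (1R,2R) (threo) side chains; TBS = tert-butyldimethylsilyl; ArS = 4-{[(1R,2R)-1-(TBS-oxy)-1-(3,4-dimethoxyphenyl)propan-2-yl]oxy}-3-methoxyphenyl; 3,4-dimethoxyphenylmagnesium bromide is taken as the purchased THF solution.

Step 1
Reactants: 1 ethyl (S)-lactate; 2 4-bromo-2-methoxyphenol
Product: 3 ethyl (2R)-2-(4-bromo-2-methoxyphenoxy)propanoate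
Conditions: PPh3, diisopropyl azodicarboxylate, THF, 0 °C to rt
Reagents that add atoms: none
Why: Mitsunobu etherification of an α-hydroxy ester by a phenol runs by SN2 inversion, so the (S)-lactate should give the (R)-aryl ether with the aryloxy group on the methyl-bearing carbon and no regiochemical ambiguity.

Step 2
Reactants: 3 ethyl (2R)-2-(4-bromo-2-methoxyphenoxy)propanoate
Product: 4 (2R)-2-(4-bromo-2-methoxyphenoxy)-N-methoxy-N-methylpropanamide
Conditions: MeNH(OMe)·HCl, iPrMgCl, THF, −20 to 0 °C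
Reagents that add atoms: N,O-dimethylhydroxylamine hydrochloride, CNOC.Cl
Why: Aminolysis of the ester by the magnesium amide (Weinreb amide formation) is fast at low temperature and should leave the α-aryloxy stereocentre untouched.

Step 3
Reactants: 4 (2R)-2-(4-bromo-2-methoxyphenoxy)-N-methoxy-N-methylpropanamide; 5 3,4-dimethoxyphenylmagnesium bromide
Product: 6 (2R)-2-(4-bromo-2-methoxyphenoxy)-1-(3,4-dimethoxyphenyl)propan-1-one
Conditions: THF, −10 to 0 °C; aq. NH4Cl
Reagents that add atoms: none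
Why: Grignard addition to an N-methoxy-N-methylamide (Weinreb ketone synthesis) stops at the chelated tetrahedral adduct, so the base-sensitive α-aryloxy ketone is released only on mildly acidic work-up.

Step 4
Reactants: 6 (2R)-2-(4-bromo-2-methoxyphenoxy)-1-(3,4-dimethoxyphenyl)propan-1-one
Product: 7 (1R,2R)-2-(4-bromo-2-methoxyphenoxy)-1-(3,4-dimethoxyphenyl)propan-1-ol (threo)
Conditions: (R)-1-methyl-3,3-diphenyltetrahydro-1H,3H-pyrrolo[1,2-c][1,3,2]oxazaborole (0.5 equiv), BH3·SMe2, THF, −20 °C; MeOH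
Reagents that add atoms: none
Why: Corey–Bakshi–Shibata reduction delivers hydride under reagent control, and the (R)-oxazaborolidine and the Felkin–Anh preference of the α-aryloxy ketone should both favour the (1R) carbinol, giving the threo ether alcohol.

Step 5
Reactants: 7 (1R,2R)-2-(4-bromo-2-methoxyphenoxy)-1-(3,4-dimethoxyphenyl)propan-1-ol
Product: 8 ArS–Br, the TBS ether of 7
Conditions: TBSOTf, 2,6-lutidine, CH2Cl2, −78 to 0 °C
Reagents that add atoms: tert-butyldimethylsilyl trifluoromethanesulfonate, CC(C)(C)[Si](C)(C)OS(=O)(=O)C(F)(F)F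
Why: Silylation of the hindered secondary benzylic alcohol with a silyl triflate and a hindered base masks the only O–H bond, which would otherwise be captured by the carbene later.

Step 6
Reactants: 8 ArS–Br
Product: 10 ArS–CHO (the side-chain aldehyde), via aryllithium 9 (not isolated)
Conditions: nBuLi, THF, −78 °C; DMF, −78 to 0 °C; aq. NH4Cl
Reagents that add atoms: N,N-dimethylformamide, CN(C)C=O
Why: Bromine–lithium exchange at −78 °C is far faster than any deprotonation, and the aryllithium is formylated by DMF (Bouveault aldehyde synthesis).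

Step 7
Reactants: 10 ArS–CHO
Product: 11 ArS–CH2OH
Conditions: NaBH4, MeOH/THF, 0 °C
Reagents that add atoms: none
Why: Borohydride reduction of the aryl aldehyde is chemoselective because nothing else in the molecule is reducible under these conditions.

Step 8
Reactants: 11 ArS–CH2OH
Product: 12 ArS–CH2Br
Conditions: CBr4, PPh3, 2,6-lutidine, CH2Cl2, 0 °C; used at once
Reagents that add atoms: carbon tetrabromide, BrC(Br)(Br)Br
Why: The Appel reaction converts the primary benzylic alcohol into the bromide under neutral conditions that spare the benzylic silyl ether.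

Step 9
Reactants: 10 ArS–CHO
Product: 14 (1S,2R)-1-(ArS)-2-methylbut-3-en-1-ol (syn), via borinate ester 13 (not isolated)
Conditions: (Z)-but-2-ene, KOtBu, nBuLi, THF, −78 to −45 °C; (−)-B-methoxydiisopinocampheylborane, −78 °C; BF3·OEt2; 10, −78 °C; NaOH, H2O2, rt
Reagents that add atoms: (Z)-but-2-ene, C/C=C\C
Why: Brown crotylboration passes through a closed chair (Zimmerman–Traxler) transition state, so the Z reagent gives the syn relationship and the isopinocampheyl groups of the (+)-α-pinene series direct attack to the si face of the aryl aldehyde, setting C5 as S and C4 as R.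

Step 10
Reactants: 14 (1S,2R)-1-(ArS)-2-methylbut-3-en-1-ol; 12 ArS–CH2Br
Product: 15 (1S,2R)-1-(ArS)-1-[(ArS)methoxy]-2-methylbut-3-ene
Conditions: NaH, Bu4NI (cat.), THF/DMF, 0 °C to rt
Reagents that add atoms: none
Why: Williamson etherification alkylates the alkoxide at oxygen only, so the acid-labile electron-rich benzylic stereocentre C5 never passes through a cation and keeps its configuration.

Step 11
Reactants: 15 (1S,2R)-1-(ArS)-1-[(ArS)methoxy]-2-methylbut-3-ene
Product: 17 (3R,4S)-4-(ArS)-4-[(ArS)methoxy]-3-methylbutan-1-ol, via alkylborane 16 (not isolated)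
Conditions: 9-borabicyclo[3.3.1]nonane, THF, 0 °C to rt; NaOH, H2O2, 0 °C
Reagents that add atoms: hydrogen peroxide, OO
Why: Hydroboration–oxidation with a bulky dialkylborane places boron, and then oxygen, on the terminal carbon of the monosubstituted alkene (anti-Markovnikov).

Step 12
Reactants: 17 (3R,4S)-4-(ArS)-4-[(ArS)methoxy]-3-methylbutan-1-ol
Product: 18 (3R,4S)-4-(ArS)-4-[(ArS)methoxy]-3-methylbutanoic acid
Conditions: 2,2,6,6-tetramethylpiperidin-1-oxyl (cat.), PhI(OAc)2, MeCN/H2O, rt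
Reagents that add atoms: water, O
Why: Oxoammonium-mediated oxidation (nitroxyl catalysis) takes the primary alcohol through the aldehyde hydrate to the acid under near-neutral conditions tolerated by silyl and benzylic ethers.

Step 13
Reactants: 18 (3R,4S)-4-(ArS)-4-[(ArS)methoxy]-3-methylbutanoic acid
Product: 19 methyl (3R,4S)-4-(ArS)-4-[(ArS)methoxy]-3-methylbutanoate
Conditions: MeI, K2CO3, DMF, rt
Reagents that add atoms: iodomethane, CI
Why: SN2 alkylation of the carboxylate is a mild esterification that touches no other group.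

Step 14
Reactants: 19 methyl (3R,4S)-4-(ArS)-4-[(ArS)methoxy]-3-methylbutanoate
Product: 20 methyl (3R,4S)-2-benzoyl-4-(ArS)-4-[(ArS)methoxy]-3-methylbutanoate (both C2 epimers)
Conditions: NaH, PhCO2Me, 1,2-dimethoxyethane, reflux; aq. NH4Cl
Reagents that add atoms: methyl benzoate, COC(=O)c1ccccc1
Why: Crossed Claisen condensation with a non-enolisable ester is driven by deprotonation of the β-keto ester formed and activates the future C3 for diazo transfer, while the β-carbon carries no leaving group that could be eliminated.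

Step 15
Reactants: 20 methyl (3R,4S)-2-benzoyl-4-(ArS)-4-[(ArS)methoxy]-3-methylbutanoate
Product: 21 methyl (3R,4S)-2-diazo-4-(ArS)-4-[(ArS)methoxy]-3-methylbutanoate (precursor of the key step)
Conditions: 4-O2NC6H4SO2N3, DBU, CH2Cl2, 0 °C
Reagents that add atoms: 4-nitrobenzenesulfonyl azide, [N-]=[N+]=NS(=O)(=O)c1ccc(cc1)[N+](=O)[O-]
Why: In this Regitz deacylative diazo transfer the β-keto ester enolate adds to the sulfonyl azide and the adduct fragments with loss of the benzoyl group as the N-sulfonyl benzamide, leaving the α-diazo ester.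

Step 16
Reactants: 21 methyl (3R,4S)-2-diazo-4-(ArS)-4-[(ArS)methoxy]-3-methylbutanoate
Product: 22 methyl (2S,3R,4R,5S)-2,5-bis(ArS)-4-methyltetrahydrofuran-3-carboxylate
Conditions: Rh2(O2CCPh3)4 (1 mol %), 4 Å molecular sieves, CH2Cl2, −78 to −40 °C, slow addition of 21
Reagents that add atoms: none
Why: Rh2(O2CCPh3)4 should expel N2 from 21 to give an electrophilic rhodium carbene at C3, which inserts into a C2–H bond in a concerted, asynchronous three-centre step with hydride-transfer character; the closest known reaction type is the dirhodium-catalysed 1,5 C–H insertion of α-alkyl-α-diazo esters into benzylic ether C–H bonds to give 2-aryl-tetrahydrofuran-3-carboxylates. The tetrahydrofuran ring is closed by this 1,5 insertion, C3 bonding to C2 across the chain C3–C4–C5–O1–C2. C3 should be set by the C4 stereocentre: in the insertion geometry the small C4–H, not the C4 methyl, eclipses the ester, so the ester ends trans to the C4 methyl. C2 should be set by the catalyst wall together with the geometry fixed at C4 and C5: ester and rhodium lie on opposite faces of the forming ring, the C2 aryl turns away from the triphenylacetate ligands onto the ester face (2,3-cis), and this places it trans to the pseudo-equatorial C5 aryl. The step needs chemoselectivity for C2–H insertion over 1,2-hydride migration from C4–H and over attack on the C5 aryl ring; the C2–H bond is doubly activated (the lone pair of O1 and the 4-alkoxyaryl group stabilise the developing positive charge), and the large triphenylacetate ligands together with the low temperature disfavour the competing hydride migration.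

Step 17
Reactants: 22 methyl (2S,3R,4R,5S)-2,5-bis(ArS)-4-methyltetrahydrofuran-3-carboxylate
Product: 23 [(2S,3S,4R,5S)-2,5-bis(ArS)-4-methyltetrahydrofuran-3-yl]methanol
Conditions: iBu2AlH, CH2Cl2, −78 to 0 °C; aq. KNaC4H4O6
Reagents that add atoms: none
Why: Hydride reduction of the ester to the primary alcohol is non-basic and removes the carbonyl that makes C3–H epimerisable, so the kinetically set C3 configuration is preserved.

Step 18
Reactants: 23 [(2S,3S,4R,5S)-2,5-bis(ArS)-4-methyltetrahydrofuran-3-yl]methanol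
Product: 24 [(2S,3S,4R,5S)-2,5-bis(ArS)-4-methyltetrahydrofuran-3-yl]methyl methanesulfonate
Conditions: MsCl, Et3N, CH2Cl2, 0 °C
Reagents that add atoms: methanesulfonyl chloride, CS(=O)(=O)Cl
Why: Sulfonylation of the primary alcohol turns it into a leaving group without touching any stereocentre.

Step 19
Reactants: 24 [(2S,3S,4R,5S)-2,5-bis(ArS)-4-methyltetrahydrofuran-3-yl]methyl methanesulfonate
Product: 25 (2S,3R,4R,5S)-2,5-bis(ArS)-3,4-dimethyltetrahydrofuran (bis-TBS manassantin A)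
Conditions: LiBHEt3, THF, 0 to 40 °C
Reagents that add atoms: none
Why: The strongly nucleophilic borohydride displaces the primary sulfonate by SN2 hydride delivery, converting CH2OMs into the C3 methyl group.

Step 20
Reactants: 25 (2S,3R,4R,5S)-2,5-bis(ArS)-3,4-dimethyltetrahydrofuran
Product: 26 manassantin A
Conditions: Bu4NF, THF, rt
Reagents that add atoms: none
Why: Fluoride-mediated desilylation frees both secondary benzylic alcohols under non-acidic conditions that cannot epimerise the diaryl tetrahydrofuran.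

Compound list
1 | ethyl (S)-lactate | C[C@H](O)C(=O)OCC | starting material
2 | 4-bromo-2-methoxyphenol | COc1cc(Br)ccc1O | starting material
3 | ethyl (2R)-2-(4-bromo-2-methoxyphenoxy)propanoate | C[C@@H](Oc1ccc(Br)cc1OC)C(=O)OCC | intermediate
4 | (2R)-2-(4-bromo-2-methoxyphenoxy)-N-methoxy-N-methylpropanamide | C[C@@H](Oc1ccc(Br)cc1OC)C(=O)N(C)OC | intermediate
5 | 3,4-dimethoxyphenylmagnesium bromide | COc1ccc([Mg]Br)cc1OC | starting material
6 | (2R)-2-(4-bromo-2-methoxyphenoxy)-1-(3,4-dimethoxyphenyl)propan-1-one | C[C@@H](Oc1ccc(Br)cc1OC)C(=O)c1ccc(OC)c(OC)c1 | intermediate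
7 | (1R,2R)-2-(4-bromo-2-methoxyphenoxy)-1-(3,4-dimethoxyphenyl)propan-1-ol | COc1ccc([C@@H](O)[C@@H](C)Oc2ccc(Br)cc2OC)cc1OC | intermediate
8 | ArS–Br, TBS ether of 7 | COc1ccc([C@@H](O[Si](C)(C)C(C)(C)C)[C@@H](C)Oc2ccc(Br)cc2OC)cc1OC | intermediate
9 | ArS–Li, aryllithium | COc1ccc([C@@H](O[Si](C)(C)C(C)(C)C)[C@@H](C)Oc2ccc([Li])cc2OC)cc1OC | intermediate (not isolated)
10 | ArS–CHO, side-chain aldehyde | COc1ccc([C@@H](O[Si](C)(C)C(C)(C)C)[C@@H](C)Oc2ccc(C=O)cc2OC)cc1OC | intermediate
11 | ArS–CH2OH | COc1ccc([C@@H](O[Si](C)(C)C(C)(C)C)[C@@H](C)Oc2ccc(CO)cc2OC)cc1OC | intermediate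
12 | ArS–CH2Br | COc1ccc([C@@H](O[Si](C)(C)C(C)(C)C)[C@@H](C)Oc2ccc(CBr)cc2OC)cc1OC | intermediate
13 | O-(diisopinocampheylboryl) derivative of 14 (borinate ester) | B(O[C@H](c1ccc(O[C@H](C)[C@H](O[Si](C)(C)C(C)(C)C)c2ccc(OC)c(OC)c2)c(OC)c1)[C@H](C)C=C)([C@@H]1C[C@@H]2C[C@H]([C@H]1C)C2(C)C)[C@@H]1C[C@@H]2C[C@H]([C@H]1C)C2(C)C | intermediate (not isolated)
14 | (1S,2R)-1-(ArS)-2-methylbut-3-en-1-ol | O[C@H](c1ccc(O[C@H](C)[C@H](O[Si](C)(C)C(C)(C)C)c2ccc(OC)c(OC)c2)c(OC)c1)[C@H](C)C=C | intermediate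
15 | (1S,2R)-1-(ArS)-1-[(ArS)methoxy]-2-methylbut-3-ene | COc1ccc([C@@H](O[Si](C)(C)C(C)(C)C)[C@@H](C)Oc2ccc(CO[C@H](c3ccc(O[C@H](C)[C@H](O[Si](C)(C)C(C)(C)C)c4ccc(OC)c(OC)c4)c(OC)c3)[C@H](C)C=C)cc2OC)cc1OC | intermediate
16 | B-alkyl-9-borabicyclo[3.3.1]nonane adduct of 15 | COc1ccc([C@@H](O[Si](C)(C)C(C)(C)C)[C@@H](C)Oc2ccc(CO[C@H](c3ccc(O[C@H](C)[C@H](O[Si](C)(C)C(C)(C)C)c4ccc(OC)c(OC)c4)c(OC)c3)[C@H](C)CCB5C6CCCC5CCC6)cc2OC)cc1OC | intermediate (not isolated)
17 | (3R,4S)-4-(ArS)-4-[(ArS)methoxy]-3-methylbutan-1-ol | COc1ccc([C@@H](O[Si](C)(C)C(C)(C)C)[C@@H](C)Oc2ccc(CO[C@H](c3ccc(O[C@H](C)[C@H](O[Si](C)(C)C(C)(C)C)c4ccc(OC)c(OC)c4)c(OC)c3)[C@H](C)CCO)cc2OC)cc1OC | intermediate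
18 | (3R,4S)-4-(ArS)-4-[(ArS)methoxy]-3-methylbutanoic acid | COc1ccc([C@@H](O[Si](C)(C)C(C)(C)C)[C@@H](C)Oc2ccc(CO[C@H](c3ccc(O[C@H](C)[C@H](O[Si](C)(C)C(C)(C)C)c4ccc(OC)c(OC)c4)c(OC)c3)[C@H](C)CC(=O)O)cc2OC)cc1OC | intermediate
19 | methyl (3R,4S)-4-(ArS)-4-[(ArS)methoxy]-3-methylbutanoate | COc1ccc([C@@H](O[Si](C)(C)C(C)(C)C)[C@@H](C)Oc2ccc(CO[C@H](c3ccc(O[C@H](C)[C@H](O[Si](C)(C)C(C)(C)C)c4ccc(OC)c(OC)c4)c(OC)c3)[C@H](C)CC(=O)OC)cc2OC)cc1OC | intermediate
20 | methyl (3R,4S)-2-benzoyl-4-(ArS)-4-[(ArS)methoxy]-3-methylbutanoate | COc1ccc([C@@H](O[Si](C)(C)C(C)(C)C)[C@@H](C)Oc2ccc(CO[C@H](c3ccc(O[C@H](C)[C@H](O[Si](C)(C)C(C)(C)C)c4ccc(OC)c(OC)c4)c(OC)c3)[C@H](C)C(C(=O)c5ccccc5)C(=O)OC)cc2OC)cc1OC | intermediate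
21 | methyl (3R,4S)-2-diazo-4-(ArS)-4-[(ArS)methoxy]-3-methylbutanoate | COc1ccc([C@@H](O[Si](C)(C)C(C)(C)C)[C@@H](C)Oc2ccc(CO[C@H](c3ccc(O[C@H](C)[C@H](O[Si](C)(C)C(C)(C)C)c4ccc(OC)c(OC)c4)c(OC)c3)[C@H](C)C(=[N+]=[N-])C(=O)OC)cc2OC)cc1OC | intermediate
22 | methyl (2S,3R,4R,5S)-2,5-bis(ArS)-4-methyltetrahydrofuran-3-carboxylate | COc1ccc([C@@H](O[Si](C)(C)C(C)(C)C)[C@@H](C)Oc2ccc([C@H]3O[C@H](c4ccc(O[C@H](C)[C@H](O[Si](C)(C)C(C)(C)C)c5ccc(OC)c(OC)c5)c(OC)c4)[C@H](C)[C@H]3C(=O)OC)cc2OC)cc1OC | intermediate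
23 | [(2S,3S,4R,5S)-2,5-bis(ArS)-4-methyltetrahydrofuran-3-yl]methanol | COc1ccc([C@@H](O[Si](C)(C)C(C)(C)C)[C@@H](C)Oc2ccc([C@H]3O[C@H](c4ccc(O[C@H](C)[C@H](O[Si](C)(C)C(C)(C)C)c5ccc(OC)c(OC)c5)c(OC)c4)[C@H](C)[C@H]3CO)cc2OC)cc1OC | intermediate
24 | [(2S,3S,4R,5S)-2,5-bis(ArS)-4-methyltetrahydrofuran-3-yl]methyl methanesulfonate | COc1ccc([C@@H](O[Si](C)(C)C(C)(C)C)[C@@H](C)Oc2ccc([C@H]3O[C@H](c4ccc(O[C@H](C)[C@H](O[Si](C)(C)C(C)(C)C)c5ccc(OC)c(OC)c5)c(OC)c4)[C@H](C)[C@H]3COS(C)(=O)=O)cc2OC)cc1OC | intermediate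
25 | (2S,3R,4R,5S)-2,5-bis(ArS)-3,4-dimethyltetrahydrofuran (bis-TBS manassantin A) | COc1ccc([C@@H](O[Si](C)(C)C(C)(C)C)[C@@H](C)Oc2ccc([C@H]3O[C@H](c4ccc(O[C@H](C)[C@H](O[Si](C)(C)C(C)(C)C)c5ccc(OC)c(OC)c5)c(OC)c4)[C@H](C)[C@H]3C)cc2OC)cc1OC | intermediate
26 | manassantin A | COc1ccc([C@@H](O)[C@@H](C)Oc2ccc([C@H]3O[C@H](c4ccc(O[C@H](C)[C@H](O)c5ccc(OC)c(OC)c5)c(OC)c4)[C@H](C)[C@H]3C)cc2OC)cc1OC | target

Total step count: 20 steps.
Longest linear sequence: 19 steps (steps 1–8 and 10–20, running through benzylic bromide 12; step 9, which turns aldehyde 10 into alcohol 14, is the one-step convergent branch).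

Steps most likely to fail

1. Step 16. Three processes could defeat it: 1,2-hydride migration from C4 to the carbene carbon outrunning insertion; electrophilic attack of the carbene on the electron-rich C5 aryl ring; and insertion through the other diastereomeric arrangement, giving the wrong face at C2 or C3. The fallback closes the ring instead by C2–aryl bond formation on a five-membered oxocarbenium ion, setting out from alcohol 14 and aryl bromide 8 and rejoining the route at 25. Hydroboration–oxidation of 14 (9-borabicyclo[3.3.1]nonane; NaOH, H2O2) would give the 1,4-diol F1. Oxidative lactonisation (2,2,6,6-tetramethylpiperidin-1-oxyl, PhI(OAc)2, CH2Cl2) would give the cis-4,5 lactone F2. Enolate methylation (LiN(SiMe3)2, MeI, THF, −78 °C), anti to the C4 methyl and C5 aryl groups, would give the 3,4-trans lactone F3. Reduction with iBu2AlH would give the lactol F4, and PhSO2H with CaCl2 in CH2Cl2 the 2-sulfonyl tetrahydrofuran F5. The arylzinc bromide F6, made from 8 by bromine–lithium exchange (nBuLi, giving 9) and ZnBr2, would ionise F5 and add to the oxocarbenium ion cis to the C3 methyl group, the known preference of arylzinc additions to such 2-sulfonyl cyclic ethers, to give 25.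

2. Step 4. Facial selectivity at the ketone could erode if the oxazaborolidine does not distinguish the branched aryloxyalkyl group from the aryl group well enough. The fallback sets out from ketone 6 and returns at 7. Chelation-controlled reduction with Zn(BH4)2 (Et2O, −20 °C, zinc bridging the carbonyl and ether oxygens) would give the erythro alcohol F7. Mitsunobu esterification with 4-nitrobenzoic acid (PPh3, diisopropyl azodicarboxylate) would invert C1 to give the threo 4-nitrobenzoate F8, and methanolysis (K2CO3, MeOH) would give 7.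

3. Step 19. Hydride could attack at sulfur (S–O cleavage that returns the alcohol), or SN2 displacement could be sluggish at a primary carbon flanked by two ring substituents. The fallback sets out from alcohol 23 and returns at 25. I2, PPh3 and imidazole would give the primary iodide F9, and radical dehalogenation (Bu3SnH, azobisisobutyronitrile, toluene, 80 °C) would give 25.

Further compounds
F1 | step 16 | (3R,4S)-4-(ArS)-3-methylbutane-1,4-diol | O[C@H](c1ccc(O[C@H](C)[C@H](O[Si](C)(C)C(C)(C)C)c2ccc(OC)c(OC)c2)c(OC)c1)[C@H](C)CCO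
F2 | step 16 | (4R,5S)-5-(ArS)-4-methyldihydrofuran-2(3H)-one | O1[C@H](c2ccc(O[C@H](C)[C@H](O[Si](C)(C)C(C)(C)C)c3ccc(OC)c(OC)c3)c(OC)c2)[C@H](C)CC1=O
F3 | step 16 | (3R,4R,5S)-5-(ArS)-3,4-dimethyldihydrofuran-2(3H)-one | O1[C@H](c2ccc(O[C@H](C)[C@H](O[Si](C)(C)C(C)(C)C)c3ccc(OC)c(OC)c3)c(OC)c2)[C@H](C)[C@@H](C)C1=O
F4 | step 16 | (3R,4R,5S)-5-(ArS)-3,4-dimethyltetrahydrofuran-2-ol (both anomers) | O1[C@H](c2ccc(O[C@H](C)[C@H](O[Si](C)(C)C(C)(C)C)c3ccc(OC)c(OC)c3)c(OC)c2)[C@H](C)[C@@H](C)C1O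
F5 | step 16 | (3R,4R,5S)-2-(benzenesulfonyl)-5-(ArS)-3,4-dimethyltetrahydrofuran | O1[C@H](c2ccc(O[C@H](C)[C@H](O[Si](C)(C)C(C)(C)C)c3ccc(OC)c(OC)c3)c(OC)c2)[C@H](C)[C@@H](C)C1S(=O)(=O)c1ccccc1
F6 | step 16 | ArS–ZnBr, arylzinc bromide | COc1ccc([C@@H](O[Si](C)(C)C(C)(C)C)[C@@H](C)Oc2ccc([Zn]Br)cc2OC)cc1OC
F7 | step 4 | (1S,2R)-2-(4-bromo-2-methoxyphenoxy)-1-(3,4-dimethoxyphenyl)propan-1-ol | COc1ccc([C@H](O)[C@@H](C)Oc2ccc(Br)cc2OC)cc1OC
F8 | step 4 | (1R,2R)-2-(4-bromo-2-methoxyphenoxy)-1-(3,4-dimethoxyphenyl)propyl 4-nitrobenzoate | COc1ccc([C@@H](OC(=O)c3ccc(cc3)[N+](=O)[O-])[C@@H](C)Oc2ccc(Br)cc2OC)cc1OC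
F9 | step 19 | (2S,3R,4R,5S)-2,5-bis(ArS)-3-(iodomethyl)-4-methyltetrahydrofuran | COc1ccc([C@@H](O[Si](C)(C)C(C)(C)C)[C@@H](C)Oc2ccc([C@H]3O[C@H](c4ccc(O[C@H](C)[C@H](O[Si](C)(C)C(C)(C)C)c5ccc(OC)c(OC)c5)c(OC)c4)[C@H](C)[C@H]3CI)cc2OC)cc1OC
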